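**Assumption:** the target is taken exactly as the SMILES is written, i.e. (2E,5R,6R,7R,9S,10E,12E,15R,16Z,18E) in the chain with a trans (5S,6R)-lactone; RAMP and (E)-pent-2-en-4-yn-1-ol are taken as purchasable.

## Retrosynthetic overview

1. Numbering: chain C1 (CO2H) to C19, lactone carbinol carbon C20, methyl-bearing ring carbon C21. Last step: fluoride removal of one TES ether and the 2-(trimethylsilyl)ethyl ester from 34.
2. Key disconnection C9–C10: nickel/titanocene radical cross-electrophile coupling of epoxy ketone 18 (C1–C9 plus the CH2O carbon) with dienyl bromide 33 (C10–C24). The C9 α-keto radical from epoxide homolysis sets C9 under ligand control and frees the CH2OH.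
3. 18 comes from Enders alkylation (C5), reagent-controlled Brown anti-crotylation (C6, C7), Negishi carboalumination/acylation ((2E)-enoate) and C8 homologation to the epoxy ketone.
4. 33 comes from Suzuki coupling (C17–C18) of the Zhao–Wittig (Z)-vinyl iodide 26 (C15 from a second Enders alkylation) with lactone boronate 32.
5. Ring order: the only ring, the dihydropyranone, is closed first by RCM of acrylate 30 (step 19), before any fragment union.

## Route

**Step 1**
Reactants: 1 propanal
Product: 2 (E)-N-[(2R)-2-(methoxymethyl)pyrrolidin-1-yl]propan-1-imine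
Conditions: RAMP, Et2O, MgSO4, 0 °C → rt (made on a scale that serves steps 2 and 14)
Reagents that add atoms: (R)-1-amino-2-(methoxymethyl)pyrrolidine (RAMP), COC[C@H]1CCCN1N
Why: Condensation of an aldehyde with a 1,1-disubstituted hydrazine gives the (E)-hydrazone (Enders hydrazone formation); no stereocentre is formed.

**Step 2**
Reactants: 2 (E)-N-[(2R)-2-(methoxymethyl)pyrrolidin-1-yl]propan-1-imine; 3 3-bromoprop-1-yne
Product: 4 (E,2R)-N-[(2R)-2-(methoxymethyl)pyrrolidin-1-yl]-2-methylpent-4-yn-1-imine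
Conditions: LiN(i-Pr)2, THF, 0 °C; 3, −100 °C → rt
Reagents that add atoms: none
Why: Enders RAMP-hydrazone alkylation: the chelated lithium azaenolate is alkylated on the face left open by the auxiliary, and RAMP gives the (R) centre that becomes C5.

**Step 3**
Reactants: 4 (E,2R)-N-[(2R)-2-(methoxymethyl)pyrrolidin-1-yl]-2-methylpent-4-yn-1-imine
Product: 6 (2R)-2-methylpent-4-ynal, via hydrazonium iodide 5 (not isolated)
Conditions: MeI (excess), 60 °C; then 3 M aq. HCl/n-pentane, rt; pentane solution used directly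
Reagents that add atoms: water, O; iodomethane, CI (its methyl group is found in 5 and leaves with the auxiliary)
Why: N-methylation turns the hydrazone into a hydrazonium salt that hydrolyses in the two-phase acid system without epimerising the α-centre (Enders hydrazone cleavage).

**Step 4**
Reactants: 7 (E)-but-2-ene
Product: 9 (E)-but-2-enyldiisopinocampheylborane, via crotylpotassium 8 (not isolated)
Conditions: 7, KOt-Bu, n-BuLi, THF, −78 → −45 °C; (−)-Ipc2BOMe, −78 °C; BF3·OEt2, −78 °C; one batch, kept at −78 °C and divided at once by cold cannula between the flasks of steps 5 and 17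
Reagents that add atoms: (−)-B-methoxydiisopinocampheylborane, COB([C@@H]1C[C@@H]2C[C@H]([C@H]1C)C2(C)C)[C@@H]1C[C@@H]2C[C@H]([C@H]1C)C2(C)C; potassium tert-butoxide, CC(C)(C)[O-].[K+] (its potassium is found in 8 and leaves as the methoxytrifluoroborate salt)
Why: Schlosser metalation of (E)-but-2-ene gives (E)-crotylpotassium, which keeps its geometry below −45 °C, and transmetalation to boron followed by removal of methoxide with BF3 gives the (E)-crotylborane with the alkene geometry retained (Brown crotylborane preparation); no stereocentre is formed, and the reagent does not isomerise at −78 °C.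

**Step 5**
Reactants: 6 (2R)-2-methylpent-4-ynal; 9 (E)-but-2-enyldiisopinocampheylborane
Product: 10 (3S,4R,5R)-3,5-dimethyloct-1-en-7-yn-4-ol
Conditions: 9 (first portion of the step 4 batch, 1.3 equiv), THF, −78 °C; 6 in pentane, −78 °C, 4 h; 3 M NaOH, 30% H2O2, rt
Reagents that add atoms: none
Why: Brown crotylboration through a chair transition state: the (E)-crotyl group gives the 6,7-anti relationship, the Ipc groups derived from (+)-α-pinene deliver it to the Si face (6R), and this strong reagent control overrides the small intrinsic facial bias of the α-methyl aldehyde, so the anti,anti triad (5R,6R and the centre that becomes 7R) is the major diastereomer and minor isomers are removed by chromatography.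

**Step 6**
Reactants: 10 (3S,4R,5R)-3,5-dimethyloct-1-en-7-yn-4-ol
Product: 11 (3S,4R,5R)-3,5-dimethyl-4-(triethylsilyloxy)oct-1-en-7-yne
Conditions: Et3SiCl, imidazole, DMAP (cat.), DMF, rt
Reagents that add atoms: chlorotriethylsilane, CC[Si](Cl)(CC)CC
Why: Silyl ether formation protects the C6 hydroxyl for the organometallic and oxidation steps; no stereocentre is touched.

**Step 7**
Reactants: 11 (3S,4R,5R)-3,5-dimethyl-4-(triethylsilyloxy)oct-1-en-7-yne
Product: 13 2-(trimethylsilyl)ethyl (2E,5R,6R,7S)-3,5,7-trimethyl-6-(triethylsilyloxy)nona-2,8-dienoate, via alkenyldimethylalane 12 (not isolated)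
Conditions: Me3Al (3 equiv), Cp2ZrCl2 (25 mol %), ClCH2CH2Cl, 0 °C → rt; then ClCO2CH2CH2SiMe3, 0 °C → rt
Reagents that add atoms: trimethylaluminium, C[Al](C)C; 2-(trimethylsilyl)ethyl chloroformate, C[Si](C)(C)CCOC(Cl)=O
Why: Negishi zirconium-catalysed carboalumination adds Me and Al syn across the terminal alkyne (Me to the internal carbon), and acylation of the alkenylalane by the chloroformate with retention gives only the (2E)-3-methyl enoate; the alkene and silyl ether are inert.

**Step 8**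
Reactants: 13 2-(trimethylsilyl)ethyl (2E,5R,6R,7S)-3,5,7-trimethyl-6-(triethylsilyloxy)nona-2,8-dienoate
Product: 14 2-(trimethylsilyl)ethyl (2E,5R,6R,7R)-3,5,7-trimethyl-8-oxo-6-(triethylsilyloxy)oct-2-enoate
Conditions: O3, CH2Cl2, −78 °C (indicator end point); PPh3, −78 °C → rt
Reagents that add atoms: ozone, [O-][O+]=O
Why: Ozonolysis is selective for the monosubstituted alkene over the electron-poor trisubstituted enoate, and the reductive work-up gives the C8 aldehyde without epimerising C7.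

**Step 9**
Reactants: 14 2-(trimethylsilyl)ethyl (2E,5R,6R,7R)-3,5,7-trimethyl-8-oxo-6-(triethylsilyloxy)oct-2-enoate; 15 vinylmagnesium bromide
Product: 16 2-(trimethylsilyl)ethyl (2E,5R,6R,7S)-8-hydroxy-3,5,7-trimethyl-6-(triethylsilyloxy)deca-2,9-dienoate (both C8 epimers)
Conditions: 15, THF, −78 °C; aq. NH4Cl
Reagents that add atoms: none
Why: Grignard 1,2-addition to the aldehyde is much faster than attack on the hindered conjugated ester at −78 °C; the C8 configuration is irrelevant because C8 is oxidised in step 11.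

**Step 10**
Reactants: 16 2-(trimethylsilyl)ethyl (2E,5R,6R,7S)-8-hydroxy-3,5,7-trimethyl-6-(triethylsilyloxy)deca-2,9-dienoate
Product: 17 2-(trimethylsilyl)ethyl (2E,5R,6R,7S)-8-hydroxy-3,5,7-trimethyl-8-(oxiran-2-yl)-6-(triethylsilyloxy)oct-2-enoate (epimer mixture at C8 and C9)
Conditions: VO(acac)2 (5 mol %), t-BuOOH, CH2Cl2, 0 °C → rt
Reagents that add atoms: tert-butyl hydroperoxide, CC(C)(C)OO
Why: Vanadium-catalysed hydroxyl-directed epoxidation touches only the allylic-alcohol alkene under neutral conditions; both epoxide configurations are acceptable because C9 becomes a planar radical in step 21.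

**Step 11**
Reactants: 17 2-(trimethylsilyl)ethyl (2E,5R,6R,7S)-8-hydroxy-3,5,7-trimethyl-8-(oxiran-2-yl)-6-(triethylsilyloxy)oct-2-enoate
Product: 18 2-(trimethylsilyl)ethyl (2E,5R,6R,7R)-3,5,7-trimethyl-8-(oxiran-2-yl)-8-oxo-6-(triethylsilyloxy)oct-2-enoate (both oxirane epimers)
Conditions: Dess–Martin periodinane, pyridine, CH2Cl2, 0 °C → rt
Reagents that add atoms: none
Why: Dess–Martin oxidation converts the epoxy alcohol to the α,β-epoxy ketone under non-basic conditions, so the C7 centre next to the new ketone is kept.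

**Step 12**
Reactants: 19 (E)-pent-2-en-4-yn-1-ol
Product: 21 (2E,4E)-5-bromo-4-methylpenta-2,4-dien-1-ol, via dienylalane 20 (not isolated)
Conditions: Me3Al (3 equiv), Cp2ZrCl2 (25 mol %), CH2Cl2, 0 °C → rt; then N-bromosuccinimide, THF, −78 °C; dilute aq. HCl
Reagents that add atoms: trimethylaluminium, C[Al](C)C; N-bromosuccinimide, O=C1CCC(=O)N1Br
Why: Negishi carboalumination of the enyne (syn addition, Me to the internal carbon) and bromination of the alkenylalane with retention give the (E)-2-methylalkenyl bromide that becomes C10=C11.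

**Step 13**
Reactants: 21 (2E,4E)-5-bromo-4-methylpenta-2,4-dien-1-ol
Product: 22 (1E,3E)-1,5-dibromo-2-methylpenta-1,3-diene
Conditions: CBr4, PPh3, CH2Cl2, 0 °C
Reagents that add atoms: tetrabromomethane, BrC(Br)(Br)Br
Why: Appel bromination turns the primary allylic alcohol into the conjugated primary bromide; the alkenyl bromide is untouched.

**Step 14**
Reactants: 2 (E)-N-[(2R)-2-(methoxymethyl)pyrrolidin-1-yl]propan-1-imine; 22 (1E,3E)-1,5-dibromo-2-methylpenta-1,3-diene
Product: 23 (E,2R,4E,6E)-7-bromo-N-[(2R)-2-(methoxymethyl)pyrrolidin-1-yl]-2,6-dimethylhepta-4,6-dien-1-imine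
Conditions: LiN(i-Pr)2, THF, 0 °C; 22, −100 °C → rt
Reagents that add atoms: none
Why: Enders RAMP-hydrazone alkylation by SN2 at the allylic bromide only (the alkenyl bromide is inert) sets the (R) centre that becomes C15, by the same facial control as in step 2.

**Step 15**
Reactants: 23 (E,2R,4E,6E)-7-bromo-N-[(2R)-2-(methoxymethyl)pyrrolidin-1-yl]-2,6-dimethylhepta-4,6-dien-1-imine
Product: 25 (2R,4E,6E)-7-bromo-2,6-dimethylhepta-4,6-dienal, via hydrazonium iodide 24 (not isolated)
Conditions: MeI (excess), 60 °C; then 3 M aq. HCl/n-pentane, rt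
Reagents that add atoms: water, O; iodomethane, CI (its methyl group is found in 24 and leaves with the auxiliary)
Why: Enders cleavage by N-methylation and two-phase hydrolysis frees the α-methyl aldehyde without epimerisation; diene and alkenyl bromide tolerate dilute acid.

**Step 16**
Reactants: 25 (2R,4E,6E)-7-bromo-2,6-dimethylhepta-4,6-dienal
Product: 26 (1E,3E,6R,7Z)-1-bromo-8-iodo-2,6-dimethyldeca-1,3,7-triene
Conditions: [Ph3PCH2CH2CH3]I, n-BuLi, THF, rt; I2, −78 °C; NaN(SiMe3)2, −20 °C; 25, −78 → −20 °C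
Reagents that add atoms: propyltriphenylphosphonium iodide, CCC[P+](c1ccccc1)(c1ccccc1)c1ccccc1.[I-]; iodine, II
Why: Stork–Zhao–Wittig olefination: the non-stabilised α-iodo ylide reacts under kinetic control to put iodine cis to the aldehyde-derived carbon, giving the (Z)-2-iodoalkene (16Z after coupling); the low temperature protects C15.

**Step 17**
Reactants: 27 acrolein; 9 (E)-but-2-enyldiisopinocampheylborane
Product: 28 (3R,4S)-4-methylhexa-1,5-dien-3-ol
Conditions: 9 (second portion of the step 4 batch, 1.3 equiv), THF, −78 °C; 27 (freshly distilled), −78 °C, 3 h; 3 M NaOH, 30% H2O2, rt; distillation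
Reagents that add atoms: none
Why: Brown crotylboration: the (E)-crotyl group gives the anti relationship and the same batch of 9 as in step 5 attacks the Si face, setting C20 (R) and C21 (S), which is the trans arrangement of the lactone.

**Step 18**
Reactants: 28 (3R,4S)-4-methylhexa-1,5-dien-3-ol; 29 acryloyl chloride
Product: 30 (3R,4S)-4-methylhexa-1,5-dien-3-yl prop-2-enoate
Conditions: Et3N, DMAP (cat.), CH2Cl2, 0 °C
Reagents that add atoms: none
Why: O-acylation of the secondary alcohol; no stereocentre is touched.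

**Step 19**
Reactants: 30 (3R,4S)-4-methylhexa-1,5-dien-3-yl prop-2-enoate
Product: 32 (5S,6R)-5-methyl-6-[(E)-2-(4,4,5,5-tetramethyl-1,3,2-dioxaborolan-2-yl)ethenyl]-5,6-dihydro-2H-pyran-2-one, via vinyl lactone 31 (not isolated)
Conditions: second-generation Hoveyda–Grubbs catalyst (5 mol %), CH2Cl2 (5 mM), 40 °C; then vinylboronic acid pinacol ester (5 equiv), concentrate to 0.2 M, further catalyst (5 mol %), 40 °C
Reagents that add atoms: vinylboronic acid pinacol ester, C=CB1OC(C)(C)C(C)(C)O1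
Why: Tandem ring-closing/cross metathesis: the acrylate closes onto the homoallylic vinyl group to give the six-membered lactone (favoured over the five-ring alternative), and the remaining vinyl group undergoes E-selective cross metathesis with the vinyl boronate; C20 and C21 are untouched.

**Step 20**
Reactants: 26 (1E,3E,6R,7Z)-1-bromo-8-iodo-2,6-dimethyldeca-1,3,7-triene; 32 (5S,6R)-5-methyl-6-[(E)-2-(4,4,5,5-tetramethyl-1,3,2-dioxaborolan-2-yl)ethenyl]-5,6-dihydro-2H-pyran-2-one
Product: 33 (5S,6R)-6-[(1E,3Z,5R,7E,9E)-10-bromo-3-ethyl-5,9-dimethyldeca-1,3,7,9-tetraenyl]-5-methyl-5,6-dihydro-2H-pyran-2-one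
Conditions: Pd(PPh3)4 (5 mol %), TlOEt (1.5 equiv), THF/H2O (3:1), rt
Reagents that add atoms: none
Why: Suzuki–Miyaura coupling with retention at both alkenyl partners gives the (16Z,18E)-diene; at room temperature zerovalent palladium inserts into the C–I bond only, so the C10 bromide survives.

**Step 21**
Reactants: 18 2-(trimethylsilyl)ethyl (2E,5R,6R,7R)-3,5,7-trimethyl-8-(oxiran-2-yl)-8-oxo-6-(triethylsilyloxy)oct-2-enoate; 33 (5S,6R)-6-[(1E,3Z,5R,7E,9E)-10-bromo-3-ethyl-5,9-dimethyldeca-1,3,7,9-tetraenyl]-5-methyl-5,6-dihydro-2H-pyran-2-one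
Product: 34 2-(trimethylsilyl)ethyl (2E,5R,6R,7R,9S,10E,12E,15R,16Z,18E)-17-ethyl-9-(hydroxymethyl)-3,5,7,11,15-pentamethyl-19-[(2R,3S)-3-methyl-6-oxo-3,6-dihydro-2H-pyran-2-yl]-8-oxo-6-(triethylsilyloxy)nonadeca-2,10,12,16,18-pentaenoate
Conditions: NiBr2(diglyme) (10 mol %), (4S,4'S)-4,4'-diisopropyl-4,4',5,5'-tetrahydro-2,2'-bioxazole (12 mol %), Cp2TiCl2 (15 mol %), Mn powder (3 equiv), 2,4,6-collidine·HCl (1.5 equiv), THF/DMA (4:1), 0 °C → rt, 18 (1.5 equiv) added slowly
Reagents that add atoms: none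
Why: Proposed new method: Cp2TiCl (trivalent titanium, regenerated by Mn) opens the epoxy ketone by homolysis of the C9–O bond, as in the known reductive opening of α,β-epoxy ketones, to give the planar C9 α-keto radical with the oxygen held on CH2 as a titanium alkoxide; this radical is caught by the alkenylnickel bromide formed from 33 and zerovalent nickel, and reductive elimination from the resulting trivalent nickel complex forms C9–C10 with the chiral bioxazoline deciding the C9 configuration (both epoxide epimers converge on 9S), after which collidinium chloride protonates the alkoxide to the free CH2OH with no base present that could epimerise C9; the closest known reaction types are the nickel/titanocene co-catalysed reductive cross-electrophile coupling of epoxides with aryl and alkenyl halides and the stereoconvergent nickel/bis(oxazoline) alkenylation of racemic α-bromo ketones.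

**Step 22**
Reactants: 34 2-(trimethylsilyl)ethyl (2E,5R,6R,7R,9S,10E,12E,15R,16Z,18E)-17-ethyl-9-(hydroxymethyl)-3,5,7,11,15-pentamethyl-19-[(2R,3S)-3-methyl-6-oxo-3,6-dihydro-2H-pyran-2-yl]-8-oxo-6-(triethylsilyloxy)nonadeca-2,10,12,16,18-pentaenoate
Product: 35 (2E,5R,6R,7R,9S,10E,12E,15R,16Z,18E)-17-ethyl-6-hydroxy-9-(hydroxymethyl)-3,5,7,11,15-pentamethyl-19-[(2R,3S)-3-methyl-6-oxo-3,6-dihydro-2H-pyran-2-yl]-8-oxononadeca-2,10,12,16,18-pentaenoic acid
Conditions: TASF (6 equiv), DMF/H2O (20:1), 0 °C → rt; cold dilute aq. HCl to pH 4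
Reagents that add atoms: none
Why: Fluoride-induced desilylation removes the TES ether and fragments the 2-(trimethylsilyl)ethyl ester (β-elimination to ethylene) in one operation; TASF is a weakly basic fluoride source used for β-hydroxy ketones prone to retro-aldol, so C7 and C9 should survive.

## Compound list

1 | propanal | CCC=O | starting material
2 | (E)-N-[(2R)-2-(methoxymethyl)pyrrolidin-1-yl]propan-1-imine | CC/C=N/N1CCC[C@@H]1COC | intermediate
3 | 3-bromoprop-1-yne | C#CCBr | starting material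
4 | (E,2R)-N-[(2R)-2-(methoxymethyl)pyrrolidin-1-yl]-2-methylpent-4-yn-1-imine | C#CC[C@@H](C)/C=N/N1CCC[C@@H]1COC | intermediate
5 | (2R)-2-(methoxymethyl)-1-methyl-1-{[(1E,2R)-2-methylpent-4-yn-1-ylidene]amino}pyrrolidin-1-ium iodide | C#CC[C@@H](C)/C=N/[N+]1(C)CCC[C@@H]1COC.[I-] | intermediate
6 | (2R)-2-methylpent-4-ynal | O=C[C@H](C)CC#C | intermediate
7 | (E)-but-2-ene | C/C=C/C | starting material
8 | (E)-but-2-enylpotassium (crotylpotassium) | C/C=C/C[K] | intermediate
9 | (E)-but-2-enyldiisopinocampheylborane, Ipc groups derived from (+)-α-pinene | C/C=C/CB([C@@H]1C[C@@H]2C[C@H]([C@H]1C)C2(C)C)[C@@H]1C[C@@H]2C[C@H]([C@H]1C)C2(C)C | intermediate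
10 | (3S,4R,5R)-3,5-dimethyloct-1-en-7-yn-4-ol | C=C[C@H](C)[C@H](O)[C@H](C)CC#C | intermediate
11 | (3S,4R,5R)-3,5-dimethyl-4-(triethylsilyloxy)oct-1-en-7-yne | C=C[C@H](C)[C@H](O[Si](CC)(CC)CC)[C@H](C)CC#C | intermediate
12 | dimethyl[(1E,4R,5R,6S)-2,4,6-trimethyl-5-(triethylsilyloxy)octa-1,7-dienyl]alane | C=C[C@H](C)[C@H](O[Si](CC)(CC)CC)[C@H](C)C/C(C)=C/[Al](C)C | intermediate
13 | 2-(trimethylsilyl)ethyl (2E,5R,6R,7S)-3,5,7-trimethyl-6-(triethylsilyloxy)nona-2,8-dienoate | C=C[C@H](C)[C@H](O[Si](CC)(CC)CC)[C@H](C)C/C(C)=C/C(=O)OCC[Si](C)(C)C | intermediate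
14 | 2-(trimethylsilyl)ethyl (2E,5R,6R,7R)-3,5,7-trimethyl-8-oxo-6-(triethylsilyloxy)oct-2-enoate | O=C[C@H](C)[C@H](O[Si](CC)(CC)CC)[C@H](C)C/C(C)=C/C(=O)OCC[Si](C)(C)C | intermediate
15 | vinylmagnesium bromide | C=C[Mg]Br | starting material
16 | 2-(trimethylsilyl)ethyl (2E,5R,6R,7S)-8-hydroxy-3,5,7-trimethyl-6-(triethylsilyloxy)deca-2,9-dienoate (both C8 epimers) | C=CC(O)[C@H](C)[C@H](O[Si](CC)(CC)CC)[C@H](C)C/C(C)=C/C(=O)OCC[Si](C)(C)C | intermediate
17 | 2-(trimethylsilyl)ethyl (2E,5R,6R,7S)-8-hydroxy-3,5,7-trimethyl-8-(oxiran-2-yl)-6-(triethylsilyloxy)oct-2-enoate (epimer mixture at C8 and C9) | OC(C1CO1)[C@H](C)[C@H](O[Si](CC)(CC)CC)[C@H](C)C/C(C)=C/C(=O)OCC[Si](C)(C)C | intermediate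
18 | 2-(trimethylsilyl)ethyl (2E,5R,6R,7R)-3,5,7-trimethyl-8-(oxiran-2-yl)-8-oxo-6-(triethylsilyloxy)oct-2-enoate (both oxirane epimers) | O=C(C1CO1)[C@H](C)[C@H](O[Si](CC)(CC)CC)[C@H](C)C/C(C)=C/C(=O)OCC[Si](C)(C)C | intermediate
19 | (E)-pent-2-en-4-yn-1-ol | C#C/C=C/CO | starting material
20 | [(1E,3E)-5-(dimethylalumanyloxy)-2-methylpenta-1,3-dienyl]dimethylalane | C[Al](C)/C=C(C)/C=C/CO[Al](C)C | intermediate
21 | (2E,4E)-5-bromo-4-methylpenta-2,4-dien-1-ol | OC/C=C/C(C)=C/Br | intermediate
22 | (1E,3E)-1,5-dibromo-2-methylpenta-1,3-diene | BrC/C=C/C(C)=C/Br | intermediate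
23 | (E,2R,4E,6E)-7-bromo-N-[(2R)-2-(methoxymethyl)pyrrolidin-1-yl]-2,6-dimethylhepta-4,6-dien-1-imine | Br/C=C(C)/C=C/C[C@@H](C)/C=N/N1CCC[C@@H]1COC | intermediate
24 | (2R)-1-{[(1E,2R,4E,6E)-7-bromo-2,6-dimethylhepta-4,6-dien-1-ylidene]amino}-2-(methoxymethyl)-1-methylpyrrolidin-1-ium iodide | Br/C=C(C)/C=C/C[C@@H](C)/C=N/[N+]1(C)CCC[C@@H]1COC.[I-] | intermediate
25 | (2R,4E,6E)-7-bromo-2,6-dimethylhepta-4,6-dienal | O=C[C@H](C)C/C=C/C(C)=C/Br | intermediate
26 | (1E,3E,6R,7Z)-1-bromo-8-iodo-2,6-dimethyldeca-1,3,7-triene | CC/C(I)=C/[C@H](C)C/C=C/C(C)=C/Br | intermediate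
27 | acrolein | C=CC=O | starting material
28 | (3R,4S)-4-methylhexa-1,5-dien-3-ol | C=C[C@@H](O)[C@@H](C)C=C | intermediate
29 | acryloyl chloride | C=CC(Cl)=O | starting material
30 | (3R,4S)-4-methylhexa-1,5-dien-3-yl prop-2-enoate | C=C[C@@H](OC(=O)C=C)[C@@H](C)C=C | intermediate
31 | (5S,6R)-6-ethenyl-5-methyl-5,6-dihydro-2H-pyran-2-one | C=C[C@H]1OC(=O)C=C[C@@H]1C | intermediate
32 | (5S,6R)-5-methyl-6-[(E)-2-(4,4,5,5-tetramethyl-1,3,2-dioxaborolan-2-yl)ethenyl]-5,6-dihydro-2H-pyran-2-one | CC1(C)OB(/C=C/[C@H]2OC(=O)C=C[C@@H]2C)OC1(C)C | intermediate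
33 | (5S,6R)-6-[(1E,3Z,5R,7E,9E)-10-bromo-3-ethyl-5,9-dimethyldeca-1,3,7,9-tetraenyl]-5-methyl-5,6-dihydro-2H-pyran-2-one | CCC(=C/[C@H](C)C/C=C/C(C)=C/Br)/C=C/[C@H]1OC(=O)C=C[C@@H]1C | intermediate
34 | 2-(trimethylsilyl)ethyl (2E,5R,6R,7R,9S,10E,12E,15R,16Z,18E)-17-ethyl-9-(hydroxymethyl)-3,5,7,11,15-pentamethyl-19-[(2R,3S)-3-methyl-6-oxo-3,6-dihydro-2H-pyran-2-yl]-8-oxo-6-(triethylsilyloxy)nonadeca-2,10,12,16,18-pentaenoate | CCC(=C/[C@H](C)C/C=C/C(C)=C/[C@@H](CO)C(=O)[C@H](C)[C@H](O[Si](CC)(CC)CC)[C@H](C)C/C(C)=C/C(=O)OCC[Si](C)(C)C)/C=C/[C@H]1OC(=O)C=C[C@@H]1C | intermediate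
35 | (2E,5R,6R,7R,9S,10E,12E,15R,16Z,18E)-17-ethyl-6-hydroxy-9-(hydroxymethyl)-3,5,7,11,15-pentamethyl-19-[(2R,3S)-3-methyl-6-oxo-3,6-dihydro-2H-pyran-2-yl]-8-oxononadeca-2,10,12,16,18-pentaenoic acid | CCC(=C/[C@H](C)C/C=C/C(C)=C/[C@@H](CO)C(=O)[C@H](C)[C@H](O)[C@H](C)C/C(C)=C/C(=O)O)/C=C/[C@H]1OC(=O)C=C[C@@H]1C | target

## Step count and risks

Total step count: 22. Longest linear sequence: 12 (steps 1–3, 5–11, 21, 22).

**Most likely to fail, 1: step 21.** The α-keto radical can be reduced further by trivalent titanium to a titanium enolate, which loses the CH2O arm or gives the simple aldol. It can also add to the dienes of 33, and zerovalent nickel can ionise the allylic lactone C–O bond. The sense and level of ligand control at C9 are not known in advance; if the first run favours the 9-epimer, the enantiomeric ligand is used. Fallback, setting out from 18 and returning at 35: reduce 18 with SmI2 (THF/MeOH, −90 °C) to the aldol 2-(trimethylsilyl)ethyl (2E,5R,6R,7R)-10-hydroxy-3,5,7-trimethyl-8-oxo-6-(triethylsilyloxy)dec-2-enoate F1. Silylate it with Et3SiCl/imidazole to the bis-TES ketone F2. Brominate the kinetic lithium enolate (LiN(SiMe3)2, −78 °C, then N-bromosuccinimide) to the α-bromo ketone F3 as a C9 epimer mixture. Couple F3 with 33 by a titanium-free stereoconvergent nickel/bis(oxazoline) reductive alkenylation (NiBr2(diglyme), chiral bis(oxazoline), Mn powder, NaI, DMA, 0 °C), which still forms C9–C10 through the α-keto radical and gives the 9-(triethylsilyloxymethyl) coupling product F4. F4 is taken to 35 under the conditions of step 22.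

**Most likely to fail, 2: step 22.** Fluoride is mildly basic and the product has an acidic C9–H next to a hydroxymethyl group, so retro-aldol loss of formaldehyde, elimination or epimerisation may occur. Fallback, setting out from 18 and returning at 35: remove both silicon groups before the sensitive centre exists. TASF converts 18 to the hydroxy acid (2E,5R,6R,7R)-6-hydroxy-3,5,7-trimethyl-8-(oxiran-2-yl)-8-oxooct-2-enoic acid F5. F5 is silylated in the flask with N,O-bis(trimethylsilyl)acetamide to its bis-TMS derivative F6. F6 is coupled with 33 under the step 21 conditions with Me3SiCl in place of collidinium chloride, giving the tris-TMS derivative F7 of the target. The three TMS groups fall off on work-up with pH 4 citrate buffer to give 35, so the radical coupling becomes the last step and no fluoride touches the product.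

**Most likely to fail, 3: step 19.** Cross metathesis at an alkene flanked by the lactone oxygen and a branched carbon may stall, and step 20 then has no boronate. Fallback, setting out from 30 and returning at 33: run only the ring closure (same catalyst, no vinyl boronate) and isolate vinyl lactone 31. Join 31 directly to iodide 26 by a Heck reaction (Pd(OAc)2, Ag2CO3, DMF, rt), in which the alkenylpalladium adds to the terminal carbon and β-hydride elimination gives the (18E)-diene 33; step 20 is then not needed (new compounds: none F0).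

## Further compounds

F1 | step 21 | 2-(trimethylsilyl)ethyl (2E,5R,6R,7R)-10-hydroxy-3,5,7-trimethyl-8-oxo-6-(triethylsilyloxy)dec-2-enoate | OCCC(=O)[C@H](C)[C@H](O[Si](CC)(CC)CC)[C@H](C)C/C(C)=C/C(=O)OCC[Si](C)(C)C
F2 | step 21 | 2-(trimethylsilyl)ethyl (2E,5R,6R,7R)-3,5,7-trimethyl-8-oxo-6,10-bis(triethylsilyloxy)dec-2-enoate | CC[Si](CC)(CC)OCCC(=O)[C@H](C)[C@H](O[Si](CC)(CC)CC)[C@H](C)C/C(C)=C/C(=O)OCC[Si](C)(C)C
F3 | step 21 | 2-(trimethylsilyl)ethyl (2E,5R,6R,7R)-9-bromo-3,5,7-trimethyl-8-oxo-6,10-bis(triethylsilyloxy)dec-2-enoate (both C9 epimers) | CC[Si](CC)(CC)OCC(Br)C(=O)[C@H](C)[C@H](O[Si](CC)(CC)CC)[C@H](C)C/C(C)=C/C(=O)OCC[Si](C)(C)C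
F4 | step 21 | 2-(trimethylsilyl)ethyl (2E,5R,6R,7R,9S,10E,12E,15R,16Z,18E)-17-ethyl-3,5,7,11,15-pentamethyl-19-[(2R,3S)-3-methyl-6-oxo-3,6-dihydro-2H-pyran-2-yl]-8-oxo-6-(triethylsilyloxy)-9-(triethylsilyloxymethyl)nonadeca-2,10,12,16,18-pentaenoate | CCC(=C/[C@H](C)C/C=C/C(C)=C/[C@@H](CO[Si](CC)(CC)CC)C(=O)[C@H](C)[C@H](O[Si](CC)(CC)CC)[C@H](C)C/C(C)=C/C(=O)OCC[Si](C)(C)C)/C=C/[C@H]1OC(=O)C=C[C@@H]1C
F5 | step 22 | (2E,5R,6R,7R)-6-hydroxy-3,5,7-trimethyl-8-(oxiran-2-yl)-8-oxooct-2-enoic acid (both oxirane epimers) | O=C(C1CO1)[C@H](C)[C@H](O)[C@H](C)C/C(C)=C/C(=O)O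
F6 | step 22 | trimethylsilyl (2E,5R,6R,7R)-3,5,7-trimethyl-8-(oxiran-2-yl)-8-oxo-6-(trimethylsilyloxy)oct-2-enoate | O=C(C1CO1)[C@H](C)[C@H](O[Si](C)(C)C)[C@H](C)C/C(C)=C/C(=O)O[Si](C)(C)C
F7 | step 22 | trimethylsilyl (2E,5R,6R,7R,9S,10E,12E,15R,16Z,18E)-17-ethyl-3,5,7,11,15-pentamethyl-19-[(2R,3S)-3-methyl-6-oxo-3,6-dihydro-2H-pyran-2-yl]-8-oxo-6-(trimethylsilyloxy)-9-(trimethylsilyloxymethyl)nonadeca-2,10,12,16,18-pentaenoate | CCC(=C/[C@H](C)C/C=C/C(C)=C/[C@@H](CO[Si](C)(C)C)C(=O)[C@H](C)[C@H](O[Si](C)(C)C)[C@H](C)C/C(C)=C/C(=O)O[Si](C)(C)C)/C=C/[C@H]1OC(=O)C=C[C@@H]1C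
F0 | step 19 | none | none
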